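**Retrosynthetic overview**

1. Feature: the target is a 3-arylcoumarin in which the 5-methoxy-2,2-dimethylchroman-6-yl ring sits on C3, next to the C4 methine that is fused through C4a to a benzene ring oxygenated at O1, C5 and C7 (a phloroglucinol ring). The C2–C3(aryl)–C4 unit is the isoflavonoid pattern, that is, a cinnamoyl chain after a 1,2-aryl shift.
2. Key disconnections: C3–C6' (chromanyl shift from Cβ to Cα of a cinnamate under Tl(III)) and C4–C4a (Friedel–Crafts closure of the pyranone by an ortho carbon of the phenyl ester). A nucleophile must occupy Cβ before the shift, so the carbon that becomes C4 is carried as a methoxy-stabilised oxocarbenium ion, stored as its dimethyl acetal. This leads back to aryl (E)-cinnamate 11 of the symmetric 3,5-bis(benzyloxy)phenol 10.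
3. Ester 11 comes from acid 9 (Knoevenagel–Doebner) and aldehyde 6, which comes from 2,4-dihydroxybenzaldehyde 1 and prenal 2 by chromenylation, hydrogenation and O-methylation.
4. Ring order: dihydropyran ring of the chroman (step 1), then the pyranone ring (step 6). O5 and O7 are told apart only afterwards (debenzylation, 7-O-benzylation, 5-O-methylation, debenzylation).

Key step: step 6

Remark: the target has no stereogenic element (C2 of the chroman is gem-dimethyl and the C3–C6' bond rotates freely), so it is one achiral compound and the only geometry to control is the (E)-alkene of 9 and 11.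

**Route**

Step 1
Reactants: 1 2,4-dihydroxybenzaldehyde; 2 3-methylbut-2-enal
Product: 4 5-hydroxy-2,2-dimethyl-2H-chromene-6-carbaldehyde, via ortho-quinone methide 3 (not isolated)
Conditions: 2 (2 equiv), pyridine, 120 °C
Reagents that add atoms: none
Why: Knoevenagel-type condensation of prenal at C3 of 1, the carbon activated by both hydroxyls, should give quinone methide 3, whose oxa-6π electrocyclisation through O4 (the 2-OH stays hydrogen-bonded to the aldehyde) closes the 2,2-dimethyl-2H-pyran ring in the angular sense (chromenylation of a resorcinol).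

Step 2
Reactants: 4 5-hydroxy-2,2-dimethyl-2H-chromene-6-carbaldehyde
Product: 5 5-hydroxy-2,2-dimethylchromane-6-carbaldehyde
Conditions: H2 (1 atm), 5% Pd/C, EtOAc, rt, stopped after 1 equiv of H2
Reagents that add atoms: none
Why: Catalytic hydrogenation, in which the cis-disubstituted styrene-type C3=C4 bond is saturated much faster than the hydrogen-bonded aryl aldehyde is reduced.

Step 3
Reactants: 5 5-hydroxy-2,2-dimethylchromane-6-carbaldehyde
Product: 6 5-methoxy-2,2-dimethylchromane-6-carbaldehyde
Conditions: MeI, K2CO3, DMF, 40 °C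
Reagents that add atoms: iodomethane, CI
Why: Williamson ether synthesis, in which carbonate in DMF deprotonates the chelated 5-OH and the phenoxide is methylated by SN2, nothing else in 5 being alkylatable.

Step 4
Reactants: 6 5-methoxy-2,2-dimethylchromane-6-carbaldehyde; 7 malonic acid
Product: 9 (E)-3-(5-methoxy-2,2-dimethylchroman-6-yl)prop-2-enoic acid, via arylidenemalonic acid 8 (not isolated)
Conditions: pyridine, piperidine (cat.), 100 °C
Reagents that add atoms: none
Why: Knoevenagel–Doebner condensation, in which the piperidine-catalysed condensation gives 8 and its decarboxylation in hot pyridine gives the thermodynamically favoured (E)-cinnamic acid.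

Step 5
Reactants: 9 (E)-3-(5-methoxy-2,2-dimethylchroman-6-yl)prop-2-enoic acid; 10 3,5-bis(benzyloxy)phenol
Product: 11 3,5-bis(benzyloxy)phenyl (E)-3-(5-methoxy-2,2-dimethylchroman-6-yl)prop-2-enoate
Conditions: DCC, DMAP (cat.), CH2Cl2, 0 °C → rt
Reagents that add atoms: none
Why: Steglich esterification, in which DMAP turns the O-acylisourea into an acylpyridinium ion that acylates the phenol under neutral conditions and leaves the (E)-alkene and the benzyl ethers untouched.

Step 6
Reactants: 11 3,5-bis(benzyloxy)phenyl (E)-3-(5-methoxy-2,2-dimethylchroman-6-yl)prop-2-enoate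
Product: 14 5,7-bis(benzyloxy)-3-(5-methoxy-2,2-dimethylchroman-6-yl)-2H-chromen-2-one, via dimethyl acetal 12 (not isolated), via 4-methoxy lactone 13 (not isolated)
Conditions: Tl(NO3)3·3H2O (1.1 equiv), MeOH–HC(OMe)3 (1:1), rt; filter, aqueous wash, evaporate; then crude 12, TFA (10 equiv), CH2Cl2 (0.02 M), 0 °C → rt
Reagents that add atoms: none
Why: Proposed new method: Tl(III) adds to Cα of the electron-rich alkene, methanol caps the Cβ benzylic cation that the ortho-methoxy/para-alkoxy chromanyl ring stabilises, and this ring then shifts from Cβ to Cα through a phenonium ion as Tl(I) leaves (new C3–C6' bond), which leaves a methoxy-stabilised oxocarbenium ion at the former Cβ that methanol stores as acetal 12. In TFA the acetal re-ionises and the ortho carbon of the ester ring, which lies ortho and para to the two benzyloxy groups, attacks the oxocarbenium ion in a 6-exo-trig Friedel–Crafts (Pechmann-type) closure (new C4–C4a bond, pyranone ring, lactone 13), after which loss of methanol through the A-ring-stabilised C4 cation and loss of H3 give the C3=C4 bond of 14. The closest known reactions are the thallium(III) nitrate rearrangement of alkyl cinnamates and chalcones to α-aryl-β,β-dimethoxy carbonyl compounds, the acid cyclisation of such acetals in the isoflavone synthesis, and the Pechmann condensation of phenols with formylacetate equivalents; new is their union on an aryl cinnamate, so that the arene capture is intramolecular. No stereocentre has to be controlled, because those at C3 and C4 of 12 and 13 are formed racemic and vanish on elimination. The step needs attack of Tl(III) on the alkene rather than on the two electron-rich rings, and migration rather than plain dimethoxylation; both rest on the strong push of the 2,4-dioxygenated aryl group into Cβ, on the O-acyl group that tempers the A ring and on a short contact time at room temperature, while the symmetry of the 3,5-disubstituted ester ring makes both ortho carbons identical, so the closure raises no regiochemical question. Should the ester ring capture the Cβ cation before methanol does, the same aryl shift in the 3-thallio-4-aryl lactone followed by loss of H3 would lead to the same coumarin 14.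

Step 7
Reactants: 14 5,7-bis(benzyloxy)-3-(5-methoxy-2,2-dimethylchroman-6-yl)-2H-chromen-2-one
Product: 15 5,7-dihydroxy-3-(5-methoxy-2,2-dimethylchroman-6-yl)-2H-chromen-2-one
Conditions: H2 (1 atm), 10% Pd/C, EtOAc–THF, rt
Reagents that add atoms: none
Why: Catalytic hydrogenolysis of the two benzyl aryl ethers, which at 1 atm should be much faster than hydrogenation of the trisubstituted, aryl-conjugated C3=C4 bond of the coumarin.

Step 8
Reactants: 15 5,7-dihydroxy-3-(5-methoxy-2,2-dimethylchroman-6-yl)-2H-chromen-2-one
Product: 16 7-(benzyloxy)-5-hydroxy-3-(5-methoxy-2,2-dimethylchroman-6-yl)-2H-chromen-2-one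
Conditions: BnBr (1.0 equiv), K2CO3 (1.0 equiv), acetone, rt
Reagents that add atoms: benzyl bromide, BrCc1ccccc1
Why: Williamson etherification with one equivalent of base and halide, in which the 7-OH (para to the C4a–C4=C3–C2=O acceptor and free of the crowding that O5 suffers next to C4a and H4) is expected to ionise and be benzylated first.

Step 9
Reactants: 16 7-(benzyloxy)-5-hydroxy-3-(5-methoxy-2,2-dimethylchroman-6-yl)-2H-chromen-2-one
Product: 17 7-(benzyloxy)-5-methoxy-3-(5-methoxy-2,2-dimethylchroman-6-yl)-2H-chromen-2-one
Conditions: MeI, K2CO3, acetone, reflux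
Reagents that add atoms: iodomethane, CI
Why: Williamson ether synthesis on the only free phenol, under anhydrous carbonate in acetone that should not open the lactone.

Step 10
Reactants: 17 7-(benzyloxy)-5-methoxy-3-(5-methoxy-2,2-dimethylchroman-6-yl)-2H-chromen-2-one
Product: 18 7-hydroxy-5-methoxy-3-(5-methoxy-2,2-dimethylchroman-6-yl)-2H-chromen-2-one
Conditions: H2 (1 atm), 10% Pd/C, EtOAc–THF, rt
Reagents that add atoms: none
Why: Catalytic hydrogenolysis of the benzyl aryl ether, selective over the coumarin C3=C4 bond as in step 7, frees the 7-OH of the target.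

**Compound list**

1 | 2,4-dihydroxybenzaldehyde | O=Cc1ccc(O)cc1O | starting material
2 | 3-methylbut-2-enal | CC(C)=CC=O | starting material
3 | 2-hydroxy-3-(3-methylbut-2-en-1-ylidene)-4-oxocyclohexa-1,5-diene-1-carbaldehyde (ortho-quinone methide) | O=CC1=C(O)C(=CC=C(C)C)C(=O)C=C1 | intermediate
4 | 5-hydroxy-2,2-dimethyl-2H-chromene-6-carbaldehyde | O=Cc1ccc2c(c1O)C=CC(C)(C)O2 | intermediate
5 | 5-hydroxy-2,2-dimethylchromane-6-carbaldehyde | O=Cc1ccc2c(c1O)CCC(C)(C)O2 | intermediate
6 | 5-methoxy-2,2-dimethylchromane-6-carbaldehyde | COc1c(C=O)ccc2OC(C)(C)CCc12 | intermediate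
7 | malonic acid | OC(=O)CC(=O)O | starting material
8 | 2-[(5-methoxy-2,2-dimethylchroman-6-yl)methylidene]propanedioic acid | COc1c(C=C(C(=O)O)C(=O)O)ccc2OC(C)(C)CCc12 | intermediate
9 | (E)-3-(5-methoxy-2,2-dimethylchroman-6-yl)prop-2-enoic acid | COc1c(/C=C/C(=O)O)ccc2OC(C)(C)CCc12 | intermediate
10 | 3,5-bis(benzyloxy)phenol | Oc1cc(OCc2ccccc2)cc(OCc2ccccc2)c1 | starting material
11 | 3,5-bis(benzyloxy)phenyl (E)-3-(5-methoxy-2,2-dimethylchroman-6-yl)prop-2-enoate | COc1c(/C=C/C(=O)Oc2cc(OCc3ccccc3)cc(OCc3ccccc3)c2)ccc2OC(C)(C)CCc12 | intermediate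
12 | 3,5-bis(benzyloxy)phenyl 3,3-dimethoxy-2-(5-methoxy-2,2-dimethylchroman-6-yl)propanoate (racemic) | COC(OC)C(C(=O)Oc1cc(OCc2ccccc2)cc(OCc2ccccc2)c1)c1ccc2OC(C)(C)CCc2c1OC | intermediate
13 | 5,7-bis(benzyloxy)-4-methoxy-3-(5-methoxy-2,2-dimethylchroman-6-yl)chroman-2-one (racemic, mixture of diastereomers) | COC1C(c2ccc3OC(C)(C)CCc3c2OC)C(=O)Oc2cc(OCc3ccccc3)cc(OCc3ccccc3)c12 | intermediate
14 | 5,7-bis(benzyloxy)-3-(5-methoxy-2,2-dimethylchroman-6-yl)-2H-chromen-2-one | COc1c(-c2cc3c(OCc4ccccc4)cc(OCc4ccccc4)cc3oc2=O)ccc2c1CCC(C)(C)O2 | intermediate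
15 | 5,7-dihydroxy-3-(5-methoxy-2,2-dimethylchroman-6-yl)-2H-chromen-2-one | COc1c(-c2cc3c(O)cc(O)cc3oc2=O)ccc2c1CCC(C)(C)O2 | intermediate
16 | 7-(benzyloxy)-5-hydroxy-3-(5-methoxy-2,2-dimethylchroman-6-yl)-2H-chromen-2-one | COc1c(-c2cc3c(O)cc(OCc4ccccc4)cc3oc2=O)ccc2c1CCC(C)(C)O2 | intermediate
17 | 7-(benzyloxy)-5-methoxy-3-(5-methoxy-2,2-dimethylchroman-6-yl)-2H-chromen-2-one | COc1c(-c2cc3c(OC)cc(OCc4ccccc4)cc3oc2=O)ccc2c1CCC(C)(C)O2 | intermediate
18 | 7-hydroxy-5-methoxy-3-(5-methoxy-2,2-dimethylchroman-6-yl)-2H-chromen-2-one | COc1c(-c2cc3c(OC)cc(O)cc3oc2=O)ccc2c1CCC(C)(C)O2 | target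

**Step count**

Total: 10 steps. Longest linear sequence: 10 steps (1 → 18).

**Steps most likely to fail**

Step 6 (the proposed new method). What may go wrong: oxidation or thallation of the benzyloxy-substituted ester ring or of the chroman ring in competition with oxythallation of the alkene, methanolysis of the aryl ester before the ring can close, or loss of benzyl groups in the acid stage. Fallback with known chemistry, setting out from 6 and 10 and returning at 14:
- Aldehyde 6 is homologated by Wittig reaction with the ylide from (methoxymethyl)triphenylphosphonium chloride and KOt-Bu in THF to the enol ether 5-methoxy-6-(2-methoxyethenyl)-2,2-dimethylchromane F1 (E/Z mixture).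
- Aqueous HCl in THF should hydrolyse it to 2-(5-methoxy-2,2-dimethylchroman-6-yl)acetaldehyde F2.
- Pinnick oxidation (NaClO2, NaH2PO4, 2-methylbut-2-ene, t-BuOH–H2O) then gives 2-(5-methoxy-2,2-dimethylchroman-6-yl)acetic acid F3.
- In parallel, phenol 10 is ortho-formylated (MgCl2, Et3N, paraformaldehyde, MeCN, reflux) to 2,4-bis(benzyloxy)-6-hydroxybenzaldehyde F4.
- Perkin–Oglialoro condensation of the acid with this aldehyde (Ac2O, Et3N, 110 °C) should close the pyranone and give 14, where the route resumes at step 7.

Step 8. What may go wrong: the alkylation fails to discriminate between the two phenols, so that 5-O-benzylation and double benzylation compete. Fallback that fixes the O5/O7 pattern before the pyranone exists, setting out from 6 and returning at 17: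
- Commercial 2,4-dihydroxy-6-methoxybenzaldehyde F5 is benzylated (BnBr, K2CO3, acetone) at its 4-OH, the 2-OH being held by the hydrogen bond to the aldehyde, to give 4-(benzyloxy)-2-hydroxy-6-methoxybenzaldehyde F6.
- Perkin–Oglialoro condensation of this aldehyde with 2-(5-methoxy-2,2-dimethylchroman-6-yl)acetic acid F3 (made from 6 as described for step 6; Ac2O, Et3N, 110 °C) should give 17 directly, and step 10 follows.

Step 1. What may go wrong: condensation at C5 instead of C3, double condensation, and self-condensation of prenal, all of which erode the angular chromene. Fallback setting out from 1 and returning at 4: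
- The non-chelated 4-OH of 1 is alkylated with 3-chloro-3-methylbut-1-yne (K2CO3, KI, CuI cat., acetone) to give 2-hydroxy-4-[(2-methylbut-3-yn-2-yl)oxy]benzaldehyde F7.
- Heating in N,N-diethylaniline (about 190 °C) should bring about the aromatic propargyl Claisen rearrangement to C3, a 1,5-hydrogen shift and oxa-6π closure to chromene 4.

**Further compounds**

F1 | step 6 | 5-methoxy-6-(2-methoxyethenyl)-2,2-dimethylchromane (E/Z mixture) | COC=Cc1ccc2OC(C)(C)CCc2c1OC
F2 | step 6 | 2-(5-methoxy-2,2-dimethylchroman-6-yl)acetaldehyde | O=CCc1ccc2OC(C)(C)CCc2c1OC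
F3 | step 6 | 2-(5-methoxy-2,2-dimethylchroman-6-yl)acetic acid | OC(=O)Cc1ccc2OC(C)(C)CCc2c1OC
F4 | step 6 | 2,4-bis(benzyloxy)-6-hydroxybenzaldehyde | O=Cc1c(O)cc(OCc2ccccc2)cc1OCc1ccccc1
F5 | step 8 | 2,4-dihydroxy-6-methoxybenzaldehyde | COc1cc(O)cc(O)c1C=O
F6 | step 8 | 4-(benzyloxy)-2-hydroxy-6-methoxybenzaldehyde | COc1cc(OCc2ccccc2)cc(O)c1C=O
F7 | step 1 | 2-hydroxy-4-[(2-methylbut-3-yn-2-yl)oxy]benzaldehyde | C#CC(C)(C)Oc1ccc(C=O)c(O)c1
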